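**Plan**

- Retrosynthesis: the C4 ketone is traced back to a spiro-1,3-dithiane; then the aryl ether bond O1–C8a of ring C is cut (C2 carbinol plus C8a bromide), then C3–C4 (lithiated 2-aryl-1,3-dithiane plus the CH2 carbon of an aryl oxirane), and last C4–C4a (formyl group on ring A).
- Forward: ring A (5-bromo-1,2,3-trimethoxybenzene) is formylated and converted into the dithiane; ring B arrives as (R)-2-(3,4-dimethoxyphenyl)oxirane; the C3–C4 bond joins the two halves, ring C closes last through O1–C8a, and C4 is unmasked at the end.
- Enabling feature: O1 sits on the ring A carbon C8a, which is ortho (through C4a) to C4. With C4 held as a dithiane, the same carbon first serves as the acyl anion for C3–C4 and then holds a C8a bromide within reach of the C2 hydroxyl, so the ether is made at the aryl carbon and not at C2.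
- Stereochemistry: C2 is the only stereocentre. It is set by CBS reduction of a bromoketone, carried through the epoxide and its opening at CH2, and the C2–O bond is never broken afterwards.

Key step: step 6

Remark: compounds 1, 4 and 6 are taken as purchased. Epoxide 8 has an electron-rich benzylic C–O bond, so it should be kept away from acid (no silica gel) and used promptly.

**Route**

Step 1
Reactants: 1 5-bromo-1,2,3-trimethoxybenzene
Product: 3 6-bromo-2,3,4-trimethoxybenzaldehyde, via α-chloro ether 2 (not isolated)
Conditions: Cl2CHOMe (1.5 equiv), TiCl4 (2 equiv), CH2Cl2, −10 °C to rt; then ice-water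
Reagents that add atoms: dichloromethyl methyl ether COC(Cl)Cl (formyl carbon); water O (carbonyl oxygen on hydrolysis of 2)
Why: Rieche formylation; the two free ring positions are equivalent by symmetry and each is ortho and para to a methoxy group, so the aldehyde can only arise between Br and OMe, which is the C4a/C8a/C5 pattern of ring A.

Step 2
Reactants: 3 6-bromo-2,3,4-trimethoxybenzaldehyde; 4 propane-1,3-dithiol
Product: 5 2-(6-bromo-2,3,4-trimethoxyphenyl)-1,3-dithiane
Conditions: BF3·OEt2 (20 mol%), CH2Cl2, 0 °C to rt
Reagents that add atoms: none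
Why: Lewis acid-catalysed dithioacetalisation of an aromatic aldehyde, which should proceed even with two ortho substituents and leaves the aryl ethers and the bromide untouched.

Step 3
Reactants: 6 2-bromo-1-(3,4-dimethoxyphenyl)ethan-1-one
Product: 7 (1R)-2-bromo-1-(3,4-dimethoxyphenyl)ethan-1-ol
Conditions: (R)-Me-CBS oxazaborolidine [(3aR)-1-methyl-3,3-diphenyltetrahydro-1H,3H-pyrrolo[1,2-c][1,3,2]oxazaborole] (10 mol%), BH3·SMe2 (0.7 equiv), THF, 0 °C; MeOH quench, aqueous work-up
Reagents that add atoms: none
Why: Corey–Bakshi–Shibata reduction; with aryl as the large group the (R)-catalyst should deliver hydride to the Si face of the ketone to give the (R)-bromohydrin (the sense that gives (S)-1-arylethanols, named R here because CH2Br outranks aryl), and 7 can be recrystallised to raise its enantiomeric purity.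

Step 4
Reactants: 7 (1R)-2-bromo-1-(3,4-dimethoxyphenyl)ethan-1-ol
Product: 8 (2R)-2-(3,4-dimethoxyphenyl)oxirane
Conditions: 2 M aq NaOH, THF, 0 °C to rt
Reagents that add atoms: none
Why: intramolecular Williamson etherification (3-exo-tet); the alkoxide displaces the primary bromide, the benzylic C–O bond is not touched so the configuration is retained, and the basic medium spares the acid-labile epoxide.

Step 5
Reactants: 5 2-(6-bromo-2,3,4-trimethoxyphenyl)-1,3-dithiane; 8 (2R)-2-(3,4-dimethoxyphenyl)oxirane
Product: 10 (1S)-2-[2-(6-bromo-2,3,4-trimethoxyphenyl)-1,3-dithian-2-yl]-1-(3,4-dimethoxyphenyl)ethan-1-ol, via lithiated dithiane 9 (not isolated)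
Conditions: LiN(iPr)2 (1.1 equiv), THF, −78 to −40 °C; then 8 (1.2 equiv), DMPU, −78 °C to rt; H2O
Reagents that add atoms: none
Why: Corey–Seebach umpolung with epoxide opening; the amide base removes the dithiane C2–H without the bromine–lithium exchange an alkyllithium would cause, and the bulky stabilised carbanion should attack the unhindered CH2 carbon of 8 by SN2, so the benzylic C–O bond and its configuration are kept (R in 8 becomes S in 10 only through the change in CIP priorities).

Step 6
Reactants: 10 (1S)-2-[2-(6-bromo-2,3,4-trimethoxyphenyl)-1,3-dithian-2-yl]-1-(3,4-dimethoxyphenyl)ethan-1-ol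
Product: 11 (2S)-2-(3,4-dimethoxyphenyl)-5,6,7-trimethoxyspiro[chromane-4,2'-[1,3]dithiane]
Conditions: CuI (10 mol%), 3,4,7,8-tetramethyl-1,10-phenanthroline (20 mol%), Cs2CO3 (2 equiv), toluene (0.05 M, degassed), 110 °C
Reagents that add atoms: none
Why: Ullmann-type C–O coupling: Cs2CO3 converts the C2 hydroxyl into an alkoxide that binds the phenanthroline-ligated monovalent copper, this copper alkoxide activates the C8a–Br bond (oxidative addition to a trivalent copper aryl or an equivalent halogen-atom transfer), and C–O reductive elimination forms the aryl ether and returns monovalent copper. The closest known reaction type is the copper-catalysed O-arylation of aliphatic alcohols with aryl bromides, used intramolecularly to make chromans and flavans from 3-(2-bromoaryl)-1-arylpropan-1-ols. Ring C closes by attack of the C2 oxygen on C8a with bromide leaving outside the new ring (formally 6-exo-trig, through a seven-membered copper metallacycle), helped by the quaternary dithiane carbon, which folds the chain (Thorpe–Ingold effect). No stereocentre is formed; the bond is made at the aryl carbon, so the C2–O bond and the S configuration of 10 pass unchanged into 11. The step needs C–O coupling to win over loss of bromine by reduction and over binding of copper by the two sulfur atoms: a copper alkoxide has no easy β-hydride path, the chelating phenanthroline should outcompete the thioethers, and six is the only ring size the tether allows. Keeping C4 as the dithiane removes the β-hydroxy ketone that carbonate at 110 °C would cleave by retro-aldol or dehydrate to the chalcone.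

Step 7
Reactants: 11 (2S)-2-(3,4-dimethoxyphenyl)-5,6,7-trimethoxyspiro[chromane-4,2'-[1,3]dithiane]
Product: 12 (2S)-2-(3,4-dimethoxyphenyl)-5,6,7-trimethoxy-2,3-dihydro-4H-chromen-4-one [(2S)-5,6,7,3',4'-pentamethoxyflavanone]
Conditions: MeI (10 equiv), CaCO3 (5 equiv), MeCN–H2O 9:1, 45 °C
Reagents that add atoms: water O
Why: alkylative dithiane hydrolysis; S-methylation gives a sulfonium leaving group, the C4 thionium ion (stabilised by the oxygen donors of ring A) is trapped by water, and CaCO3 buffers the HI, so neither acid nor base opens ring C to the chalcone and C2 is not involved.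

**Compound list**

1 | 5-bromo-1,2,3-trimethoxybenzene | COc1cc(Br)cc(OC)c1OC | starting material
2 | 1-bromo-2-[chloro(methoxy)methyl]-3,4,5-trimethoxybenzene (racemic, titanium-bound until hydrolysis) | COC(Cl)c1c(Br)cc(OC)c(OC)c1OC | intermediate
3 | 6-bromo-2,3,4-trimethoxybenzaldehyde | COc1cc(Br)c(C=O)c(OC)c1OC | intermediate
4 | propane-1,3-dithiol | SCCCS | starting material
5 | 2-(6-bromo-2,3,4-trimethoxyphenyl)-1,3-dithiane | COc1cc(Br)c(C2SCCCS2)c(OC)c1OC | intermediate
6 | 2-bromo-1-(3,4-dimethoxyphenyl)ethan-1-one | COc1ccc(C(=O)CBr)cc1OC | starting material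
7 | (1R)-2-bromo-1-(3,4-dimethoxyphenyl)ethan-1-ol | COc1ccc([C@@H](O)CBr)cc1OC | intermediate
8 | (2R)-2-(3,4-dimethoxyphenyl)oxirane | COc1ccc([C@@H]2CO2)cc1OC | intermediate
9 | [2-(6-bromo-2,3,4-trimethoxyphenyl)-1,3-dithian-2-yl]lithium | [Li]C1(SCCCS1)c1c(Br)cc(OC)c(OC)c1OC | intermediate
10 | (1S)-2-[2-(6-bromo-2,3,4-trimethoxyphenyl)-1,3-dithian-2-yl]-1-(3,4-dimethoxyphenyl)ethan-1-ol | COc1ccc([C@@H](O)CC2(SCCCS2)c3c(Br)cc(OC)c(OC)c3OC)cc1OC | intermediate
11 | (2S)-2-(3,4-dimethoxyphenyl)-5,6,7-trimethoxyspiro[chromane-4,2'-[1,3]dithiane] | COc1ccc([C@@H]2CC3(SCCCS3)c4c(cc(OC)c(OC)c4OC)O2)cc1OC | intermediate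
12 | (2S)-2-(3,4-dimethoxyphenyl)-5,6,7-trimethoxy-2,3-dihydro-4H-chromen-4-one | COc1ccc([C@@H]2CC(=O)c3c(cc(OC)c(OC)c3OC)O2)cc1OC | target

**Step count**

Total: 7 steps. Longest linear sequence: 5 steps (steps 1, 2, 5, 6, 7 from 1; the branch from 6 through steps 3, 4, 5, 6, 7 is equally long).

**Steps most likely to fail, with fallbacks**

Step 5. Removal of the dithiane C2–H, which is flanked by two ortho substituents, may be slow. Metalation next to bromine with loss of LiBr may compete, and the lithium cation may open or rearrange the electron-rich epoxide at its benzylic carbon instead of allowing attack at CH2.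
The fallback sets out from 3 and returns at 10, and builds the C3–C4 bond and the dithiane by thiol conjugate addition instead of carbanion chemistry.
- Seyferth–Gilbert homologation of 3 with the Ohira–Bestmann reagent (dimethyl (1-diazo-2-oxopropyl)phosphonate, K2CO3, MeOH, rt) should give 1-bromo-2-ethynyl-3,4,5-trimethoxybenzene F1.
- Acyl Sonogashira coupling of F1 with 3,4-dimethoxybenzoyl chloride (PdCl2(PPh3)2, CuI, Et3N, THF, rt) should give 3-(6-bromo-2,3,4-trimethoxyphenyl)-1-(3,4-dimethoxyphenyl)prop-2-yn-1-one F2. The acid chloride should add to zerovalent palladium far faster than the hindered, electron-rich aryl bromide.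
- Double conjugate addition of 4 (NaOMe, MeOH–CH2Cl2, −10 °C to rt) places both sulfur atoms on the alkyne carbon remote from the carbonyl and should give 2-[2-(6-bromo-2,3,4-trimethoxyphenyl)-1,3-dithian-2-yl]-1-(3,4-dimethoxyphenyl)ethan-1-one F3.
- CBS reduction of F3 with the (R)-oxazaborolidine and BH3·SMe2 (aryl as the large group) should then give 10.

Step 6. The two sulfur atoms next to the C–Br bond may sequester the copper, and activation of the hindered, electron-rich C8a–Br bond may be slow, so that starting material is recovered or bromine is lost by reduction.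
The fallback sets out from 10 and returns at 12, and carries C4 through the ring closure at the alcohol oxidation level, free of sulfur.
- Hydrolysis of the dithiane of 10 (MeI, CaCO3, MeCN–H2O, 45 °C) should give (3S)-1-(6-bromo-2,3,4-trimethoxyphenyl)-3-(3,4-dimethoxyphenyl)-3-hydroxypropan-1-one F4.
- Narasaka–Prasad reduction (Et2BOMe, NaBH4, THF–MeOH, −78 °C) should give the syn diol (1R,3S)-1-(6-bromo-2,3,4-trimethoxyphenyl)-3-(3,4-dimethoxyphenyl)propane-1,3-diol F5.
- The same CuI/tetramethylphenanthroline/Cs2CO3 cyclisation should give (2S,4R)-2-(3,4-dimethoxyphenyl)-5,6,7-trimethoxy-3,4-dihydro-2H-chromen-4-ol F6. Only the C3 hydroxyl can reach C–Br in a six-membered ring; the other hydroxyl would have to close a four-membered one.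
- Oxidation of F6 with Dess–Martin periodinane (NaHCO3, CH2Cl2, rt) should give 12 without base that could open ring C.

Step 7. Hydrolysis of the congested spiro thioketal may stall, and prolonged heating may open ring C to the chalcone and erode the configuration at C2.
The fallback sets out from 11 and returns at 12, and activates the thioketal by oxidation at sulfur instead of alkylation.
- NaIO4 (1 equiv, MeOH–H2O, 0 °C) should give the monosulfoxide (2S)-2-(3,4-dimethoxyphenyl)-5,6,7-trimethoxyspiro[chromane-4,2'-[1,3]dithiane] 1'-oxide F7, as a mixture of isomers at sulfur and C4.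
- Brief treatment of F7 with dilute HCl in THF at rt should release 12.

Further compounds
F1 | step 5 | 1-bromo-2-ethynyl-3,4,5-trimethoxybenzene | C#Cc1c(Br)cc(OC)c(OC)c1OC
F2 | step 5 | 3-(6-bromo-2,3,4-trimethoxyphenyl)-1-(3,4-dimethoxyphenyl)prop-2-yn-1-one | COc1ccc(C(=O)C#Cc2c(Br)cc(OC)c(OC)c2OC)cc1OC
F3 | step 5 | 2-[2-(6-bromo-2,3,4-trimethoxyphenyl)-1,3-dithian-2-yl]-1-(3,4-dimethoxyphenyl)ethan-1-one | COc1ccc(C(=O)CC2(SCCCS2)c3c(Br)cc(OC)c(OC)c3OC)cc1OC
F4 | step 6 | (3S)-1-(6-bromo-2,3,4-trimethoxyphenyl)-3-(3,4-dimethoxyphenyl)-3-hydroxypropan-1-one | COc1ccc([C@@H](O)CC(=O)c2c(Br)cc(OC)c(OC)c2OC)cc1OC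
F5 | step 6 | (1R,3S)-1-(6-bromo-2,3,4-trimethoxyphenyl)-3-(3,4-dimethoxyphenyl)propane-1,3-diol | COc1ccc([C@@H](O)C[C@@H](O)c2c(Br)cc(OC)c(OC)c2OC)cc1OC
F6 | step 6 | (2S,4R)-2-(3,4-dimethoxyphenyl)-5,6,7-trimethoxy-3,4-dihydro-2H-chromen-4-ol | COc1ccc([C@@H]2C[C@@H](O)c3c(cc(OC)c(OC)c3OC)O2)cc1OC
F7 | step 7 | (2S)-2-(3,4-dimethoxyphenyl)-5,6,7-trimethoxyspiro[chromane-4,2'-[1,3]dithiane] 1'-oxide (mixture of isomers at sulfur and C4) | COc1ccc([C@@H]2CC3(SCCCS3=O)c4c(cc(OC)c(OC)c4OC)O2)cc1OC
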